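Skeletal numbering: C1 ester carbinol, C2=C3 ring alkene, C6 hydroxylated and C10 methylated fusion carbons, C7 isopropyl carbon. The target is cut at the two bonds leaving the shared C6–C10 edge: C1–C10 of the seven-membered ring (C1 to C6, C10) and C6–C7 of the five-membered ring (C6 to C10). In the open chain this edge is a C6=C10 silyl enol ether, which first donates at C10 and afterwards accepts at C6; one cascade under a chiral acid makes the aldol closure onto the C1 aldehyde and the ene closure by the prenyl end, setting four stereocentres. The precursor is a (2Z)-farnesal with a geometrically defined C6 silyl enol ether.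

Key step: step 8

Remark 1: in the acyclic compounds skeletal C1 to C6 are chain C1 to C6, and skeletal C10, C9, C8, C7 are chain C7, C8, C9, C10; the enol ether needed is 6E (silyloxy group cis to the C7 methyl, the two chain arms cis).
Remark 2: the sense of induction of the acid cannot be derived beforehand; the IDPi acid (imidodiphosphorimidate from two BINOL units of the same hand with 3,5-bis(trifluoromethyl)phenyl groups at the 3,3' positions and N-trifluoromethylsulfonyl groups) is used as the enantiomer that leads to the configurations drawn.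
Remark 3: the enol ether is carried as the triethylsilyl and not the trimethylsilyl ether, because it must survive two further steps and should resist cleavage by the acid in step 8; its geometry is set by a stereospecific reaction and not by enolisation.
Remark 4: neryl acetate is bought as such; made from nerol with Ac2O and pyridine it would add one step.

Step 1
Reactants: 1 neryl acetate, (2Z)-3,7-dimethylocta-2,6-dien-1-yl acetate
Product: 3 (2Z)-3-methyl-6-oxohex-2-en-1-yl acetate, via 6,7-epoxyneryl acetate 2 (not isolated)
Conditions: mCPBA (1.05 equiv), CH2Cl2, 0 °C; then H5IO6, THF/H2O, 0 °C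
Reagents that add atoms: 3-chloroperoxybenzoic acid (mCPBA), OOC(=O)c1cccc(Cl)c1
Why: Prilezhaev epoxidation picks the electron-rich distal alkene over the 2,3-alkene deactivated by the allylic acetate, and periodic acid then opens the epoxide and cleaves the glycol (Malaprade cleavage) to the aldehyde, so the racemic epoxide centre disappears and the 2Z alkene is untouched.

Step 2
Reactants: 4 6-methylhept-5-en-2-one
Product: 6 6-methylhepta-1,5-dien-2-yl trifluoromethanesulfonate, via lithium enolate 5 (not isolated)
Conditions: LiN(iPr)2, THF, −78 °C; then PhNTf2, −78 → 0 °C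
Reagents that add atoms: N-phenylbis(trifluoromethanesulfonimide), O=S(=O)(N(c1ccccc1)S(=O)(=O)C(F)(F)F)C(F)(F)F
Why: Kinetic deprotonation of the methyl ketone by the hindered lithium amide at −78 °C takes a methyl hydrogen, and O-sulfonylation of the terminal enolate (enol triflate formation) gives the 1,1-disubstituted alkenyl triflate.

Step 3
Reactants: 3 (2Z)-3-methyl-6-oxohex-2-en-1-yl acetate; 6 6-methylhepta-1,5-dien-2-yl trifluoromethanesulfonate
Product: 8 (2Z)-6-hydroxy-3,11-dimethyl-7-methylidenedodeca-2,10-dien-1-yl acetate, via alkenylchromium dichloride 7 (not isolated)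
Conditions: CrCl2 (4 equiv), NiCl2 (2 mol%), DMF, rt
Reagents that add atoms: none
Why: Nozaki–Hiyama–Kishi coupling: nickel-catalysed activation of the alkenyl triflate and transfer to chromium give an alkenylchromium reagent that adds to the aldehyde alone, sparing the acetate and the alkenes; the new carbinol centre is racemic and is removed by oxidation in step 4.

Step 4
Reactants: 8 (2Z)-6-hydroxy-3,11-dimethyl-7-methylidenedodeca-2,10-dien-1-yl acetate
Product: 9 (2Z)-3,11-dimethyl-7-methylidene-6-oxododeca-2,10-dien-1-yl acetate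
Conditions: Dess–Martin periodinane, pyridine, CH2Cl2, 0 °C → rt
Reagents that add atoms: none
Why: Dess–Martin oxidation of the secondary allylic alcohol under pyridine buffer should give the α-methylene ketone without migration of the terminal double bond and without loss of the acetate.

Step 5
Reactants: 9 (2Z)-3,11-dimethyl-7-methylidene-6-oxododeca-2,10-dien-1-yl acetate
Product: 10 (2Z,6E)-3,7,11-trimethyl-6-(triethylsilyloxy)dodeca-2,6,10-trien-1-yl acetate
Conditions: Et3SiH (1.3 equiv), RhCl(PPh3)3 (1 mol%), toluene, 50 °C
Reagents that add atoms: triethylsilane, CC[SiH](CC)CC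
Why: Rhodium-catalysed 1,4-hydrosilylation of an enone with a monohydrosilane passes silicon to oxygen and hydride to the terminal methylene carbon of the metal-bound s-cis enone, so the enol ether can form only toward the former methylene-bearing carbon and the new methyl group should end cis to the silyloxy group (6E), while acetate and trisubstituted alkenes are inert.

Step 6
Reactants: 10 (2Z,6E)-3,7,11-trimethyl-6-(triethylsilyloxy)dodeca-2,6,10-trien-1-yl acetate
Product: 11 (2Z,6E)-3,7,11-trimethyl-6-(triethylsilyloxy)dodeca-2,6,10-trien-1-ol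
Conditions: iBu2AlH (2.2 equiv), CH2Cl2, −78 °C; aqueous potassium sodium tartrate
Reagents that add atoms: none
Why: Reductive cleavage of the acetate by the aluminium hydride at −78 °C (ester reduction) frees the allylic alcohol without base or protic acid, conditions under which a triethylsilyl enol ether persists, as it should in the near-neutral tartrate work-up.

Step 7
Reactants: 11 (2Z,6E)-3,7,11-trimethyl-6-(triethylsilyloxy)dodeca-2,6,10-trien-1-ol
Product: 12 (2Z,6E)-3,7,11-trimethyl-6-(triethylsilyloxy)dodeca-2,6,10-trienal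
Conditions: activated MnO2 (excess), CH2Cl2, 0 °C → rt
Reagents that add atoms: none
Why: Allylic oxidation on MnO2 is neutral and heterogeneous and turns Z allylic alcohols into Z enals without isomerisation, as in the conversion of nerol into neral, so the 2Z geometry and the enol ether should be kept.

Step 8
Reactants: 12 (2Z,6E)-3,7,11-trimethyl-6-(triethylsilyloxy)dodeca-2,6,10-trienal
Product: 14 (3R,3aS,8R,8aR)-6,8a-dimethyl-3-(prop-1-en-2-yl)-8-(triethylsilyloxy)-1,2,3,3a,4,5,8,8a-octahydroazulen-3a-ol, via monocyclic silyloxy ketone 13 (not isolated)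
Conditions: IDPi acid (5 mol%, the enantiomer that delivers 14), toluene (0.01 M), 4 Å MS, −60 → −40 °C; Et3N quench
Reagents that add atoms: none
Why: Proposed new method: the acid, turned by the first traces of 12 into its silylated ion-pair form, passes Et3Si+ to the aldehyde oxygen inside its chiral pocket, C10 of the enol ether adds to C1 (Mukaiyama aldol) and the enol silicon returns to the anion, which leaves the C1 silyl ether and the C6 ketone of 13; the same acid then activates this ketone for a six-centre carbonyl-ene reaction with the prenyl alkene, a methyl hydrogen passing to the C6 oxygen and the activating group going back to the anion. Its nearest relatives in established chemistry are aldol–Prins cascades of enol ethers, ketone-ene cyclisations promoted by aluminium Lewis acids, and catalytic asymmetric Mukaiyama aldol additions run with imidodiphosphorimidate acids. The seven-membered ring forms in a 7-(enolendo)-exo-trig closure, for which the cis geometry of the C2=C3 alkene brings the aldehyde within reach of C10, and the five-membered ring forms in a 5-exo-trig closure onto the C6 carbonyl. The acid pocket chooses the Si face of the aldehyde (C1, R); with the 6E enol ether reacting through an open transition state in which the C1 oxygen is anti to the enol C6, that face is joined to the Si face of C10, so the C1 oxygen lies trans to the C10 methyl (C10, R); the tether from C10 can deliver the alkene only to the face of the C6 carbonyl on which it is anchored, so the new ring is cis-fused and the hydroxyl lies on the side of the C10 methyl (C6, S); the cyclic hydrogen transfer puts isopropenyl cis to hydroxyl (C7, R). The step needs 1,2- and not 1,4-attack on the enal and ring closure ahead of enol ether cleavage: conjugate attack at C3 would be a 5-(enolendo)-exo-trig closure that the ring geometry does not allow, the two alkyl groups on C10 and the triethylsilyl group slow protonation at carbon, and high dilution over molecular sieves suppresses intermolecular aldol addition and hydrolysis.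

Step 9
Reactants: 14 (3R,3aS,8R,8aR)-6,8a-dimethyl-3-(prop-1-en-2-yl)-8-(triethylsilyloxy)-1,2,3,3a,4,5,8,8a-octahydroazulen-3a-ol
Product: 15 (3R,3aS,8R,8aR)-6,8a-dimethyl-3-(propan-2-yl)-8-(triethylsilyloxy)-1,2,3,3a,4,5,8,8a-octahydroazulen-3a-ol
Conditions: H2 (1 atm), RhCl(PPh3)3 (10 mol%), benzene, rt
Reagents that add atoms: none
Why: Homogeneous hydrogenation with RhCl(PPh3)3 saturates the 1,1-disubstituted isopropenyl alkene far faster than the trisubstituted ring alkene, and the resulting isopropyl group adds no stereocentre.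

Step 10
Reactants: 15 (3R,3aS,8R,8aR)-6,8a-dimethyl-3-(propan-2-yl)-8-(triethylsilyloxy)-1,2,3,3a,4,5,8,8a-octahydroazulen-3a-ol
Product: 16 (3R,3aS,8R,8aR)-6,8a-dimethyl-3-(propan-2-yl)-1,2,3,3a,4,5,8,8a-octahydroazulene-3a,8-diol
Conditions: Bu4NF, THF, 0 °C → rt
Reagents that add atoms: none
Why: Fluoride-induced desilylation removes the secondary triethylsilyl ether under non-acidic conditions, which protects the tertiary alcohol from ionisation and leaves all four stereocentres untouched.

Step 11
Reactants: 16 (3R,3aS,8R,8aR)-6,8a-dimethyl-3-(propan-2-yl)-1,2,3,3a,4,5,8,8a-octahydroazulene-3a,8-diol; 17 4-methoxybenzoyl chloride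
Product: 18 (3R,3aS,8R,8aR)-3a-hydroxy-6,8a-dimethyl-3-(propan-2-yl)-1,2,3,3a,4,5,8,8a-octahydroazulen-8-yl 4-methoxybenzoate
Conditions: Et3N, DMAP (cat.), CH2Cl2, 0 °C → rt
Reagents that add atoms: 4-methoxybenzoyl chloride (17), COc1ccc(C(Cl)=O)cc1
Why: DMAP-catalysed acylation through the acylpyridinium ion esterifies the secondary allylic hydroxyl with retention, whereas the tertiary ring-fusion hydroxyl is too hindered to react.

Compound list
1 | neryl acetate, (2Z)-3,7-dimethylocta-2,6-dien-1-yl acetate | CC(=O)OC/C=C(C)\CCC=C(C)C | starting material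
2 | 6,7-epoxyneryl acetate, (2Z)-5-(3,3-dimethyloxiran-2-yl)-3-methylpent-2-en-1-yl acetate (racemic) | CC(=O)OC/C=C(C)\CCC1OC1(C)C | intermediate
3 | (2Z)-3-methyl-6-oxohex-2-en-1-yl acetate | CC(=O)OC/C=C(C)\CCC=O | intermediate
4 | 6-methylhept-5-en-2-one | CC(=O)CCC=C(C)C | starting material
5 | lithium 6-methylhepta-1,5-dien-2-olate | [Li+].[O-]C(=C)CCC=C(C)C | intermediate
6 | 6-methylhepta-1,5-dien-2-yl trifluoromethanesulfonate | C=C(OS(=O)(=O)C(F)(F)F)CCC=C(C)C | intermediate
7 | (6-methylhepta-1,5-dien-2-yl)chromium dichloride | C=C([Cr](Cl)Cl)CCC=C(C)C | intermediate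
8 | (2Z)-6-hydroxy-3,11-dimethyl-7-methylidenedodeca-2,10-dien-1-yl acetate (racemic at C6) | CC(=O)OC/C=C(C)\CCC(O)C(=C)CCC=C(C)C | intermediate
9 | (2Z)-3,11-dimethyl-7-methylidene-6-oxododeca-2,10-dien-1-yl acetate | CC(=O)OC/C=C(C)\CCC(=O)C(=C)CCC=C(C)C | intermediate
10 | (2Z,6E)-3,7,11-trimethyl-6-(triethylsilyloxy)dodeca-2,6,10-trien-1-yl acetate | CC(=O)OC/C=C(C)\CC/C(O[Si](CC)(CC)CC)=C(C)\CCC=C(C)C | intermediate
11 | (2Z,6E)-3,7,11-trimethyl-6-(triethylsilyloxy)dodeca-2,6,10-trien-1-ol | OC/C=C(C)\CC/C(O[Si](CC)(CC)CC)=C(C)\CCC=C(C)C | intermediate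
12 | (2Z,6E)-3,7,11-trimethyl-6-(triethylsilyloxy)dodeca-2,6,10-trienal | O=C/C=C(C)\CC/C(O[Si](CC)(CC)CC)=C(C)\CCC=C(C)C | intermediate
13 | (2R,3R)-2,5-dimethyl-2-(4-methylpent-3-en-1-yl)-3-(triethylsilyloxy)cyclohept-4-en-1-one (aldol stage, held on the acid) | CC[Si](CC)(CC)O[C@@H]1C=C(C)CCC(=O)[C@]1(C)CCC=C(C)C | intermediate
14 | (3R,3aS,8R,8aR)-6,8a-dimethyl-3-(prop-1-en-2-yl)-8-(triethylsilyloxy)-1,2,3,3a,4,5,8,8a-octahydroazulen-3a-ol | CC[Si](CC)(CC)O[C@@H]1C=C(C)CC[C@]2(O)[C@@H](C(C)=C)CC[C@]12C | intermediate
15 | (3R,3aS,8R,8aR)-6,8a-dimethyl-3-(propan-2-yl)-8-(triethylsilyloxy)-1,2,3,3a,4,5,8,8a-octahydroazulen-3a-ol | CC[Si](CC)(CC)O[C@@H]1C=C(C)CC[C@]2(O)[C@@H](C(C)C)CC[C@]12C | intermediate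
16 | (3R,3aS,8R,8aR)-6,8a-dimethyl-3-(propan-2-yl)-1,2,3,3a,4,5,8,8a-octahydroazulene-3a,8-diol | O[C@@H]1C=C(C)CC[C@]2(O)[C@@H](C(C)C)CC[C@]12C | intermediate
17 | 4-methoxybenzoyl chloride | COc1ccc(C(Cl)=O)cc1 | starting material
18 | (3R,3aS,8R,8aR)-3a-hydroxy-6,8a-dimethyl-3-(propan-2-yl)-1,2,3,3a,4,5,8,8a-octahydroazulen-8-yl 4-methoxybenzoate | COc1ccc(C(=O)O[C@@H]2C=C(C)CC[C@]3(O)[C@@H](C(C)C)CC[C@]23C)cc1 | target

Total step count: 11. Longest linear sequence: 10 steps (steps 1, 3, 4, 5, 6, 7, 8, 9, 10, 11 from neryl acetate); step 2 is a one-step side branch.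

Steps most likely to fail

Step 8 (new method). Three processes may defeat it: cleavage of the enol ether by the acid or by traces of water may outrun the seven-membered aldol closure; the sequence may stop at 13 if the C6 carbonyl is not activated a second time; the aldol may close with the other configuration at C1 or with poor face selection. The fallback uses known reactions only, sets out from 12 and returns at 16. BF3·OEt2 in CH2Cl2 at −78 °C effects an ordinary intramolecular Mukaiyama aldol addition to racemic 3-hydroxy-2,5-dimethyl-2-(4-methylpent-3-en-1-yl)cyclohept-4-en-1-one F1 (both carbinol epimers). Me2AlCl (2.2 equiv, −78 → 0 °C) forms the aluminium alkoxide and promotes the ketone-ene cyclisation to the racemic isopropenyl diol F2. MnO2 oxidises the allylic C1 carbinol to the hydroxy enone F3, which merges both C1 epimers and is resolved at this UV-absorbing stage by preparative chromatography on a chiral stationary phase. Me4NBH(OAc)3 in MeCN/AcOH at −20 °C (hydroxyl-directed reduction, hydride delivered from the face of the C6 hydroxyl) should give the anti isopropenyl diol F4 with the target configuration at C1, and hydrogenation as in step 9 gives 16. Oxidation followed by directed reduction makes the configuration at C1 independent of the aldol step.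

Step 5. Hydride transfer through the s-trans conformer would give the 6Z enol ether, and 1,2-reduction of the carbonyl or migration of the terminal alkene may compete. The fallback sets out from 9 and returns at 10. Conjugate reduction with stoichiometric [CuH(PPh3)]6 in benzene containing water gives the saturated ketone (2Z)-3,7,11-trimethyl-6-oxododeca-2,10-dien-1-yl acetate F5. Silylation under equilibrating conditions (Et3SiOTf, Et3N, CH2Cl2, rt) favours the more substituted enol ethers; 10 is separated on AgNO3-impregnated silica from its 6Z isomer (2Z,6Z)-3,7,11-trimethyl-6-(triethylsilyloxy)dodeca-2,6,10-trien-1-yl acetate F6, and F6 is returned to F5 with aqueous citric acid for another pass. The geometry is then secured by separation and not by the reaction.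

Step 7. The triethylsilyl enol ether may be hydrolysed or cleaved oxidatively on the oxidant surface during the slow heterogeneous oxidation. The fallback sets out from 9 and returns at 16; it carries the enol ether as its tert-butyldimethylsilyl analogue, which is far slower to hydrolyse. tBuMe2SiH with RhCl(PPh3)3 at 70 °C gives the acetate (2Z,6E)-6-(tert-butyldimethylsilyloxy)-3,7,11-trimethyldodeca-2,6,10-trien-1-yl acetate F7, iBu2AlH the corresponding alcohol F8, and MnO2 the enal F9. The conditions of step 8 give, through the aldol-stage ketone F10, the bicyclic C1 tert-butyldimethylsilyl ether F11. Bu4NF in THF at 40 °C gives the isopropenyl diol F4, and hydrogenation as in step 9 gives 16.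

Further compounds
F1 | step 8 | racemic 3-hydroxy-2,5-dimethyl-2-(4-methylpent-3-en-1-yl)cyclohept-4-en-1-one (both carbinol epimers) | OC1C=C(C)CCC(=O)C1(C)CCC=C(C)C
F2 | step 8 | racemic (3R*,3aS*,8aR*)-6,8a-dimethyl-3-(prop-1-en-2-yl)-1,2,3,3a,4,5,8,8a-octahydroazulene-3a,8-diol (both C8 epimers, one enantiomer drawn) | OC1C=C(C)CC[C@]2(O)[C@@H](C(C)=C)CC[C@]12C
F3 | step 8 | (3R,3aS,8aS)-3a-hydroxy-6,8a-dimethyl-3-(prop-1-en-2-yl)-2,3,3a,4,5,8a-hexahydroazulen-8(1H)-one (formed racemic, then resolved) | O=C1C=C(C)CC[C@]2(O)[C@@H](C(C)=C)CC[C@]12C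
F4 | step 8 | (3R,3aS,8R,8aR)-6,8a-dimethyl-3-(prop-1-en-2-yl)-1,2,3,3a,4,5,8,8a-octahydroazulene-3a,8-diol | O[C@@H]1C=C(C)CC[C@]2(O)[C@@H](C(C)=C)CC[C@]12C
F5 | step 5 | (2Z)-3,7,11-trimethyl-6-oxododeca-2,10-dien-1-yl acetate (racemic at C7) | CC(=O)OC/C=C(C)\CCC(=O)C(C)CCC=C(C)C
F6 | step 5 | (2Z,6Z)-3,7,11-trimethyl-6-(triethylsilyloxy)dodeca-2,6,10-trien-1-yl acetate | CC(=O)OC/C=C(C)\CC/C(O[Si](CC)(CC)CC)=C(C)/CCC=C(C)C
F7 | step 7 | (2Z,6E)-6-(tert-butyldimethylsilyloxy)-3,7,11-trimethyldodeca-2,6,10-trien-1-yl acetate | CC(=O)OC/C=C(C)\CC/C(O[Si](C)(C)C(C)(C)C)=C(C)\CCC=C(C)C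
F8 | step 7 | (2Z,6E)-6-(tert-butyldimethylsilyloxy)-3,7,11-trimethyldodeca-2,6,10-trien-1-ol | OC/C=C(C)\CC/C(O[Si](C)(C)C(C)(C)C)=C(C)\CCC=C(C)C
F9 | step 7 | (2Z,6E)-6-(tert-butyldimethylsilyloxy)-3,7,11-trimethyldodeca-2,6,10-trienal | O=C/C=C(C)\CC/C(O[Si](C)(C)C(C)(C)C)=C(C)\CCC=C(C)C
F10 | step 7 | (2R,3R)-3-(tert-butyldimethylsilyloxy)-2,5-dimethyl-2-(4-methylpent-3-en-1-yl)cyclohept-4-en-1-one (not isolated) | CC(C)(C)[Si](C)(C)O[C@@H]1C=C(C)CCC(=O)[C@]1(C)CCC=C(C)C
F11 | step 7 | (3R,3aS,8R,8aR)-8-(tert-butyldimethylsilyloxy)-6,8a-dimethyl-3-(prop-1-en-2-yl)-1,2,3,3a,4,5,8,8a-octahydroazulen-3a-ol | CC(C)(C)[Si](C)(C)O[C@@H]1C=C(C)CC[C@]2(O)[C@@H](C(C)=C)CC[C@]12C
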